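**Retrosynthetic overview** (ring numbering: C1 carries the side chain, C2–H, C3=O, C4–CH3, C5–OCH3, C6=O)

1. Target ⇐ 3‑hydroxy‑5‑methoxy‑4‑methylphenyl tiglate, oxidised last at its free para carbon C6 ⇐ ester and protecting‑group exchange ⇐ a resorcinol monosilyl ether that already holds the whole carbon skeleton.
2. Resorcinol monosilyl ether ⇐ 3‑alkenylcyclobutenone + 1‑(triisopropylsiloxy)propyne in one thermal benzannulation that forges C5–C4 and C3–C2 and re‑closes C5–C6.
3. Enabling feature: the oxygenated ring carbons C5 and C3 stand 1,3 across the methyl‑bearing C4, and C2 and C6 carry only H at the arene stage. A ketene carbon (→ C5) and MeC≡C–OSi (→ C4, C3) map exactly onto this triad; the cyclobutenone C=C supplies C2–H and C1 with the side chain.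
4. Cyclobutenone ⇐ alkenyllithium (from an alkenylstannane ⇐ enol triflate ⇐ methyl ketone) + 3‑ethoxycyclobutenone; the stereocentre comes from methyl (S)‑glycidate opened by an isobutenyl Grignard reagent.
5. Ring order: a transient four‑membered ring, then the six‑membered carbocycle, the only ring of the target.

Key step: step 9

Remark: the stereocentre of the target is (S). Methyl (S)‑glycidate, 3‑ethoxycyclobut‑2‑en‑1‑one, tigloyl chloride and Fremy's salt are taken as commercial.

Step 1
Reactants: 1 methyl (S)-glycidate; 2 (2-methylprop-1-en-1-yl)magnesium bromide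
Product: 3 methyl (2S)-2-hydroxy-5-methylhex-4-enoate
Conditions: CuI (10 mol%), THF, −40 to −20 °C; then aq NH4Cl
Reagents that add atoms: (2-methylprop-1-en-1-yl)magnesium bromide (2), CC(C)=C[Mg]Br
Why: Copper-catalysed Grignard opening of a terminal epoxide proceeds by SN2 attack at the unsubstituted C3 of the glycidate faster than addition to the ester at low temperature, so the C2 centre of the chiral-pool epoxide is carried over untouched as the (S)-carbinol.

Step 2
Reactants: 3 methyl (2S)-2-hydroxy-5-methylhex-4-enoate; 4 tert-butyldimethylsilyl chloride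
Product: 5 methyl (2S)-2-[(tert-butyldimethylsilyl)oxy]-5-methylhex-4-enoate
Conditions: imidazole, DMF, 23 °C
Reagents that add atoms: tert-butyldimethylsilyl chloride (4), CC(C)(C)[Si](C)(C)Cl
Why: Imidazole-promoted silylation (silyl ether protection) of an unhindered secondary alcohol is routine and does not touch the stereocentre.

Step 3
Reactants: 5 methyl (2S)-2-[(tert-butyldimethylsilyl)oxy]-5-methylhex-4-enoate; 6 N,O-dimethylhydroxylamine hydrochloride
Product: 7 (2S)-2-[(tert-butyldimethylsilyl)oxy]-N-methoxy-N,5-dimethylhex-4-enamide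
Conditions: i-PrMgCl, THF, −20 °C
Reagents that add atoms: N,O-dimethylhydroxylamine hydrochloride (6), CNOC.Cl
Why: Aminolysis of the ester by the magnesium amide formed in the flask (Weinreb amide formation) is fast at −20 °C, and the bulky non-nucleophilic base does not enolise the α-silyloxy ester, so the centre is retained.

Step 4
Reactants: 7 (2S)-2-[(tert-butyldimethylsilyl)oxy]-N-methoxy-N,5-dimethylhex-4-enamide; 8 methylmagnesium bromide
Product: 9 (3S)-3-[(tert-butyldimethylsilyl)oxy]-6-methylhept-5-en-2-one
Conditions: THF, 0 °C; then cold 1 M HCl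
Reagents that add atoms: methylmagnesium bromide (8), C[Mg]Br
Why: Weinreb ketone synthesis, in which the chelated tetrahedral adduct survives until work-up and so prevents over-addition and epimerisation.

Step 5
Reactants: 9 (3S)-3-[(tert-butyldimethylsilyl)oxy]-6-methylhept-5-en-2-one; 10 N-phenylbis(trifluoromethanesulfonimide)
Product: 12 (3S)-3-[(tert-butyldimethylsilyl)oxy]-6-methylhepta-1,5-dien-2-yl trifluoromethanesulfonate, via potassium enolate 11 (not isolated)
Conditions: KHMDS, THF, −78 °C; then PhNTf2, −78 to 0 °C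
Reagents that add atoms: N-phenylbis(trifluoromethanesulfonimide) (10), O=S(=O)(N(c1ccccc1)S(=O)(=O)C(F)(F)F)C(F)(F)F
Why: Kinetic deprotonation by the hindered amide base should occur at the unhindered methyl group and not at the silyloxy-bearing methine, and O-sulfonylation of that terminal enolate (enol triflate formation) gives the 1,1-disubstituted alkenyl triflate with the stereocentre intact.

Step 6
Reactants: 12 (3S)-3-[(tert-butyldimethylsilyl)oxy]-6-methylhepta-1,5-dien-2-yl trifluoromethanesulfonate; 13 hexamethylditin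
Product: 14 tert-butyldimethyl{[(3S)-6-methyl-2-(trimethylstannyl)hepta-1,5-dien-3-yl]oxy}silane
Conditions: Pd(PPh3)4 (5 mol%), LiCl, THF, 65 °C
Reagents that add atoms: hexamethylditin (13), C[Sn](C)(C)[Sn](C)(C)C
Why: Palladium-catalysed stannylation of an alkenyl triflate with a distannane (Stille-type coupling) is a standard neutral route to 1-substituted vinylstannanes and leaves the allylic silyl ether and the prenyl alkene alone.

Step 7
Reactants: 14 tert-butyldimethyl{[(3S)-6-methyl-2-(trimethylstannyl)hepta-1,5-dien-3-yl]oxy}silane; 15 3-ethoxycyclobut-2-en-1-one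
Product: 18 3-[(3S)-3-[(tert-butyldimethylsilyl)oxy]-6-methylhepta-1,5-dien-2-yl]cyclobut-2-en-1-one, via alkenyllithium 16 (not isolated), via lithium alkoxide adduct 17 (not isolated)
Conditions: MeLi, THF, −78 °C; then 15, −78 °C; then 1 M HCl, 0 °C
Reagents that add atoms: 3-ethoxycyclobut-2-en-1-one (15), CCOC1=CC(=O)C1
Why: Tin–lithium exchange gives an α-lithiated allylic silyl ether that resists β-elimination at −78 °C and adds 1,2 to the vinylogous ester, after which acid ionises the tertiary alcohol and hydrolyses the ethoxy-stabilised cation (1,2-addition followed by hydrolytic 1,3-carbonyl transposition, the standard entry to 3-substituted cyclobutenones).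

Step 8
Reactants: 19 ethyl acetate; 20 dibromomethane; 21 chlorotriisopropylsilane
Product: 24 triisopropyl(prop-1-yn-1-yloxy)silane, via lithium dibromoenolate 22 (not isolated), via lithium ynolate 23 (not isolated)
Conditions: CH2Br2, LiTMP (2.2 equiv), THF, −78 °C; then n-BuLi, −78 to 20 °C; then i-Pr3SiCl, −78 to 0 °C
Reagents that add atoms: dibromomethane (20), BrCBr; chlorotriisopropylsilane (21), CC(C)[Si](Cl)(C(C)C)C(C)C
Why: Kowalski ester homologation, in which dibromomethyllithium acylation, enolisation, bromine–lithium exchange and 1,2-shift of the carbenoid deliver the ynolate, which the bulky silyl chloride traps on oxygen to give the isolable siloxyalkyne.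

Step 9
Reactants: 18 3-[(3S)-3-[(tert-butyldimethylsilyl)oxy]-6-methylhepta-1,5-dien-2-yl]cyclobut-2-en-1-one; 24 triisopropyl(prop-1-yn-1-yloxy)silane
Product: 29 5-[(3S)-3-[(tert-butyldimethylsilyl)oxy]-6-methylhepta-1,5-dien-2-yl]-2-methyl-3-[(triisopropylsilyl)oxy]phenol, via vinylketene 25 (not isolated), via 4-dienylcyclobutenone 26 (not isolated), via dienylketene 27 (not isolated), via cyclohexadienone 28 (not isolated)
Conditions: 24 (1.5 equiv), toluene, 80 °C then 110 °C, sealed vessel
Reagents that add atoms: none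
Why: Danheiser benzannulation, whose closest precedent is the thermal union of 3-substituted cyclobutenones with 1-siloxyalkynes to 2-alkylresorcinol monosilyl ethers: 18 opens by reversible conrotatory 4π-electrocyclic cleavage of its C1–C4 bond to vinylketene 25. The electrophilic ketene carbon of 25 is attacked by the nucleophilic methyl-bearing carbon of ynol ether 24, and the [2+2] cycloaddition closes the four-membered ring of 26, creating in one event the C5–C4 bond of the later quinone (C–OCH3 to C–CH3) and the C3–C2 bond. 26 reopens in a second 4π-electrocyclic step to dienylketene 27, and the six-membered ring is closed by thermal disrotatory 6π-electrocyclisation between the ketene carbon (C5) and the CH2 terminus (C6), after which dienone 28 tautomerises to phenol 29. No stereocentre is formed, and the (S)-silyloxy centre lies outside the reacting π-system and meets no acid, base or metal, so it should pass through unchanged. The step needs regioselectivity in the [2+2] event, secured by the matched polarisation of ketene and siloxyalkyne (the oxygen-bearing alkyne carbon bonds to C2 and not to the ketene carbon), and chemoselectivity for the alkyne over the three side-chain alkenes, secured by the far higher nucleophilicity of the siloxyalkyne used in excess. Only the isomer of 27 with the diene terminus turned inward can cyclise, and because ring opening of 26 is reversible the other isomer is recycled.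

Step 10
Reactants: 29 5-[(3S)-3-[(tert-butyldimethylsilyl)oxy]-6-methylhepta-1,5-dien-2-yl]-2-methyl-3-[(triisopropylsilyl)oxy]phenol; 30 iodomethane
Product: 31 tert-butyl{[(3S)-2-[3-methoxy-4-methyl-5-(triisopropylsiloxy)phenyl]-6-methylhepta-1,5-dien-3-yl]oxy}dimethylsilane
Conditions: K2CO3, acetone, 50 °C
Reagents that add atoms: iodomethane (30), CI
Why: Williamson O-methylation of the only free hydroxyl, the phenol derived from the ketene carbonyl, fixes that carbon as the methoxy-bearing C5 while both silyl ethers are stable to carbonate in an aprotic solvent.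

Step 11
Reactants: 31 tert-butyl{[(3S)-2-[3-methoxy-4-methyl-5-(triisopropylsiloxy)phenyl]-6-methylhepta-1,5-dien-3-yl]oxy}dimethylsilane
Product: 32 (3S)-2-[3-methoxy-4-methyl-5-(triisopropylsiloxy)phenyl]-6-methylhepta-1,5-dien-3-ol
Conditions: camphorsulfonic acid (10 mol%), MeOH–CH2Cl2, 0 to 23 °C
Reagents that add atoms: none
Why: Acid-catalysed methanolysis (selective silyl ether cleavage) removes an alkyl tert-butyldimethylsilyl ether much faster than an aryl triisopropylsilyl ether, the reverse of the order under basic or fluoride conditions, and the C–O bond of the stereocentre is not broken.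

Step 12
Reactants: 32 (3S)-2-[3-methoxy-4-methyl-5-(triisopropylsiloxy)phenyl]-6-methylhepta-1,5-dien-3-ol; 33 (2E)-2-methylbut-2-enoyl chloride (tigloyl chloride)
Product: 34 (3S)-2-[3-methoxy-4-methyl-5-(triisopropylsiloxy)phenyl]-6-methylhepta-1,5-dien-3-yl (2E)-2-methylbut-2-enoate
Conditions: pyridine, DMAP (10 mol%), CH2Cl2, 0 to 23 °C
Reagents that add atoms: (2E)-2-methylbut-2-enoyl chloride (33), C/C=C(\C)C(=O)Cl
Why: DMAP-catalysed acylation of the secondary alcohol with the acid chloride occurs at oxygen with retention, pyridine instead of a trialkylamine avoids vinylketene formation and hence deconjugation, and the (E)-tiglate is the thermodynamically favoured geometry.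

Step 13
Reactants: 34 (3S)-2-[3-methoxy-4-methyl-5-(triisopropylsiloxy)phenyl]-6-methylhepta-1,5-dien-3-yl (2E)-2-methylbut-2-enoate
Product: 35 (3S)-2-(3-hydroxy-5-methoxy-4-methylphenyl)-6-methylhepta-1,5-dien-3-yl (2E)-2-methylbut-2-enoate
Conditions: Bu4NF, AcOH, THF, 0 °C
Reagents that add atoms: none
Why: Fluoride-mediated desilylation cleaves the aryl silyl ether rapidly, and the acetic acid buffer keeps the phenoxide from attacking the tiglate ester.

Step 14
Reactants: 35 (3S)-2-(3-hydroxy-5-methoxy-4-methylphenyl)-6-methylhepta-1,5-dien-3-yl (2E)-2-methylbut-2-enoate; 36 potassium nitrosodisulfonate (Fremy's salt)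
Product: 37 (3S)-2-(5-methoxy-4-methyl-3,6-dioxocyclohexa-1,4-dien-1-yl)-6-methylhepta-1,5-dien-3-yl (2E)-2-methylbut-2-enoate
Conditions: (KSO3)2NO (2.5 equiv), KH2PO4 buffer, acetone–H2O, 23 °C
Reagents that add atoms: potassium nitrosodisulfonate (36), [K+].[K+].[O]N(S(=O)(=O)[O-])S(=O)(=O)[O-]
Why: Teuber oxidation, in which the nitroxyl radical abstracts the phenolic hydrogen and a second equivalent adds at the unsubstituted para carbon C6 to give the para-quinone, a radical process that should leave the ester and the three alkenes alone.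

**Compound list**

1 | methyl (S)-glycidate | COC(=O)[C@@H]1CO1 | starting material
2 | (2-methylprop-1-en-1-yl)magnesium bromide | CC(C)=C[Mg]Br | starting material
3 | methyl (2S)-2-hydroxy-5-methylhex-4-enoate | COC(=O)[C@@H](O)CC=C(C)C | intermediate
4 | tert-butyldimethylsilyl chloride | CC(C)(C)[Si](C)(C)Cl | starting material
5 | methyl (2S)-2-[(tert-butyldimethylsilyl)oxy]-5-methylhex-4-enoate | COC(=O)[C@@H](O[Si](C)(C)C(C)(C)C)CC=C(C)C | intermediate
6 | N,O-dimethylhydroxylamine hydrochloride | CNOC.Cl | starting material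
7 | (2S)-2-[(tert-butyldimethylsilyl)oxy]-N-methoxy-N,5-dimethylhex-4-enamide | CON(C)C(=O)[C@@H](O[Si](C)(C)C(C)(C)C)CC=C(C)C | intermediate
8 | methylmagnesium bromide | C[Mg]Br | starting material
9 | (3S)-3-[(tert-butyldimethylsilyl)oxy]-6-methylhept-5-en-2-one | CC(=O)[C@@H](O[Si](C)(C)C(C)(C)C)CC=C(C)C | intermediate
10 | N-phenylbis(trifluoromethanesulfonimide) | O=S(=O)(N(c1ccccc1)S(=O)(=O)C(F)(F)F)C(F)(F)F | starting material
11 | potassium (3S)-3-[(tert-butyldimethylsilyl)oxy]-6-methylhepta-1,5-dien-2-olate | [K+].[O-]C(=C)[C@@H](O[Si](C)(C)C(C)(C)C)CC=C(C)C | intermediate (not isolated)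
12 | (3S)-3-[(tert-butyldimethylsilyl)oxy]-6-methylhepta-1,5-dien-2-yl trifluoromethanesulfonate | C=C(OS(=O)(=O)C(F)(F)F)[C@@H](O[Si](C)(C)C(C)(C)C)CC=C(C)C | intermediate
13 | hexamethylditin | C[Sn](C)(C)[Sn](C)(C)C | starting material
14 | tert-butyldimethyl{[(3S)-6-methyl-2-(trimethylstannyl)hepta-1,5-dien-3-yl]oxy}silane | C=C([Sn](C)(C)C)[C@@H](O[Si](C)(C)C(C)(C)C)CC=C(C)C | intermediate
15 | 3-ethoxycyclobut-2-en-1-one | CCOC1=CC(=O)C1 | starting material
16 | [(3S)-3-[(tert-butyldimethylsilyl)oxy]-6-methylhepta-1,5-dien-2-yl]lithium | [Li]C(=C)[C@@H](O[Si](C)(C)C(C)(C)C)CC=C(C)C | intermediate (not isolated)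
17 | lithium 1-[(3S)-3-[(tert-butyldimethylsilyl)oxy]-6-methylhepta-1,5-dien-2-yl]-3-ethoxycyclobut-2-en-1-olate (mixture at the carbinol carbon) | [Li+].CCOC1=CC([O-])(C(=C)[C@@H](O[Si](C)(C)C(C)(C)C)CC=C(C)C)C1 | intermediate (not isolated)
18 | 3-[(3S)-3-[(tert-butyldimethylsilyl)oxy]-6-methylhepta-1,5-dien-2-yl]cyclobut-2-en-1-one | O=C1C=C(C(=C)[C@@H](O[Si](C)(C)C(C)(C)C)CC=C(C)C)C1 | intermediate
19 | ethyl acetate | CCOC(C)=O | starting material
20 | dibromomethane | BrCBr | starting material
21 | chlorotriisopropylsilane | CC(C)[Si](Cl)(C(C)C)C(C)C | starting material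
22 | lithium 1,1-dibromoprop-1-en-2-olate | [Li+].CC([O-])=C(Br)Br | intermediate (not isolated)
23 | lithium prop-1-yn-1-olate | [Li+].CC#C[O-] | intermediate (not isolated)
24 | triisopropyl(prop-1-yn-1-yloxy)silane | CC#CO[Si](C(C)C)(C(C)C)C(C)C | intermediate
25 | (5S)-5-[(tert-butyldimethylsilyl)oxy]-8-methyl-3,4-dimethylidenenona-1,7-dien-1-one (vinylketene) | O=C=CC(=C)C(=C)[C@@H](O[Si](C)(C)C(C)(C)C)CC=C(C)C | intermediate (not isolated)
26 | 4-[(4S)-4-[(tert-butyldimethylsilyl)oxy]-7-methyl-3-methylideneocta-1,6-dien-2-yl]-2-methyl-3-[(triisopropylsilyl)oxy]cyclobut-2-en-1-one (mixture at the ring sp3 carbon) | O=C1C(C)=C(O[Si](C(C)C)(C(C)C)C(C)C)C1C(=C)C(=C)[C@@H](O[Si](C)(C)C(C)(C)C)CC=C(C)C | intermediate (not isolated)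
27 | dienylketene, the ring-opened form of 26 with the methylidene terminus cis to the ketene-bearing carbon | O=C=C(C)/C(O[Si](C(C)C)(C(C)C)C(C)C)=C\C(=C)C(=C)[C@@H](O[Si](C)(C)C(C)(C)C)CC=C(C)C | intermediate (not isolated)
28 | 5-[(3S)-3-[(tert-butyldimethylsilyl)oxy]-6-methylhepta-1,5-dien-2-yl]-2-methyl-3-[(triisopropylsilyl)oxy]cyclohexa-2,4-dien-1-one | O=C1CC(C(=C)[C@@H](O[Si](C)(C)C(C)(C)C)CC=C(C)C)=CC(O[Si](C(C)C)(C(C)C)C(C)C)=C1C | intermediate (not isolated)
29 | 5-[(3S)-3-[(tert-butyldimethylsilyl)oxy]-6-methylhepta-1,5-dien-2-yl]-2-methyl-3-[(triisopropylsilyl)oxy]phenol | Cc1c(O)cc(C(=C)[C@@H](O[Si](C)(C)C(C)(C)C)CC=C(C)C)cc1O[Si](C(C)C)(C(C)C)C(C)C | intermediate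
30 | iodomethane | CI | starting material
31 | tert-butyl{[(3S)-2-[3-methoxy-4-methyl-5-(triisopropylsiloxy)phenyl]-6-methylhepta-1,5-dien-3-yl]oxy}dimethylsilane | COc1cc(C(=C)[C@@H](O[Si](C)(C)C(C)(C)C)CC=C(C)C)cc(O[Si](C(C)C)(C(C)C)C(C)C)c1C | intermediate
32 | (3S)-2-[3-methoxy-4-methyl-5-(triisopropylsiloxy)phenyl]-6-methylhepta-1,5-dien-3-ol | COc1cc(C(=C)[C@@H](O)CC=C(C)C)cc(O[Si](C(C)C)(C(C)C)C(C)C)c1C | intermediate
33 | (2E)-2-methylbut-2-enoyl chloride (tigloyl chloride) | C/C=C(\C)C(=O)Cl | starting material
34 | (3S)-2-[3-methoxy-4-methyl-5-(triisopropylsiloxy)phenyl]-6-methylhepta-1,5-dien-3-yl (2E)-2-methylbut-2-enoate | COc1cc(C(=C)[C@@H](OC(=O)/C(C)=C/C)CC=C(C)C)cc(O[Si](C(C)C)(C(C)C)C(C)C)c1C | intermediate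
35 | (3S)-2-(3-hydroxy-5-methoxy-4-methylphenyl)-6-methylhepta-1,5-dien-3-yl (2E)-2-methylbut-2-enoate | COc1cc(C(=C)[C@@H](OC(=O)/C(C)=C/C)CC=C(C)C)cc(O)c1C | intermediate
36 | potassium nitrosodisulfonate (Fremy's salt) | [K+].[K+].[O]N(S(=O)(=O)[O-])S(=O)(=O)[O-] | starting material
37 | (3S)-2-(5-methoxy-4-methyl-3,6-dioxocyclohexa-1,4-dien-1-yl)-6-methylhepta-1,5-dien-3-yl (2E)-2-methylbut-2-enoate | C=C(C1=CC(=O)C(C)=C(OC)C1=O)[C@H](CC=C(C)C)OC(=O)/C(C)=C/C | target

**Step count**

Total: 14 steps. Longest linear sequence: 13 steps (steps 1 to 7 and 9 to 14); step 8 is a one-step branch.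

**Steps most likely to fail**

1. Step 9. The vinylketene may be consumed by dimerisation or by cycloaddition with its own cross-conjugated diene before the siloxyalkyne captures it, or the phenol formed may be acylated by a second ketene. The fallback is an alkenyl–aryl cross-coupling that sets out from alkenyl triflate 12 and comes back to the route at 31. Commercial 3-methoxy-2-methylphenol (COc1cccc(O)c1C) is silylated (i-Pr3SiCl, imidazole, DMF) to triisopropyl(3-methoxy-2-methylphenoxy)silane F1. Iridium-catalysed C–H borylation ([Ir(OMe)(cod)]2, 4,4'-di-tert-butyl-2,2'-bipyridine, B2pin2, THF, 70 °C) should occur at the only ring C–H without an ortho substituent and give 2-[3-methoxy-4-methyl-5-(triisopropylsiloxy)phenyl]-4,4,5,5-tetramethyl-1,3,2-dioxaborolane F2. Suzuki–Miyaura coupling of F2 with 12 (Pd(PPh3)4, K3PO4, dioxane, 60 °C) should give 31, from which steps 11 to 14 follow unchanged.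

2. Step 7. The alkenyllithium 16 may lose silanolate by β-elimination to an allene, the cyclobutenone may be deprotonated instead of attacked, or the cross-conjugated cyclobutenone may polymerise during the acidic hydrolysis. The fallback is acylation followed by methylenation; it sets out from Weinreb amide 7 and comes back at 31. Boronate F2 of the first fallback is converted with CuBr2 (MeOH–H2O, 80 °C) into 5-bromo-1-methoxy-2-methyl-3-(triisopropylsiloxy)benzene F3. Bromine–lithium exchange (t-BuLi, THF, −78 °C) and addition of the aryllithium to 7 should give (2S)-2-[(tert-butyldimethylsilyl)oxy]-1-[3-methoxy-4-methyl-5-(triisopropylsiloxy)phenyl]-5-methylhex-4-en-1-one F4. Non-basic Petasis methylenation (Cp2TiMe2, toluene, 70 °C) should then turn the carbonyl group into the 1,1-disubstituted alkene of 31 without epimerising the neighbouring centre.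

3. Step 11. The aryl silyl ether may be lost together with the alkyl one, or cleavage at the hindered secondary position may stay incomplete under conditions mild enough to spare the allylic system. The fallback is global desilylation followed by selective aryl ester cleavage; it sets out from 31 and comes back at 35. Bu4NF (THF, 0 °C) should remove both silyl groups and give 5-[(3S)-3-hydroxy-6-methylhepta-1,5-dien-2-yl]-3-methoxy-2-methylphenol F5. Acylation of both hydroxyls with tigloyl chloride 33 (pyridine, DMAP, CH2Cl2) should give (3S)-2-{3-methoxy-4-methyl-5-[(2E)-2-methylbut-2-enoyloxy]phenyl}-6-methylhepta-1,5-dien-3-yl (2E)-2-methylbut-2-enoate F6. Brief methanolysis (K2CO3, MeOH, 0 °C) should cleave only the aryl ester, which is far more electrophilic than the hindered secondary alkyl ester, and give 35, so that steps 11 to 13 are bypassed.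

**Further compounds**

F1 | step 9 | triisopropyl(3-methoxy-2-methylphenoxy)silane | COc1cccc(O[Si](C(C)C)(C(C)C)C(C)C)c1C
F2 | step 9 | 2-[3-methoxy-4-methyl-5-(triisopropylsiloxy)phenyl]-4,4,5,5-tetramethyl-1,3,2-dioxaborolane | COc1cc(B2OC(C)(C)C(C)(C)O2)cc(O[Si](C(C)C)(C(C)C)C(C)C)c1C
F3 | step 7 | 5-bromo-1-methoxy-2-methyl-3-(triisopropylsiloxy)benzene | COc1cc(Br)cc(O[Si](C(C)C)(C(C)C)C(C)C)c1C
F4 | step 7 | (2S)-2-[(tert-butyldimethylsilyl)oxy]-1-[3-methoxy-4-methyl-5-(triisopropylsiloxy)phenyl]-5-methylhex-4-en-1-one | COc1cc(C(=O)[C@@H](O[Si](C)(C)C(C)(C)C)CC=C(C)C)cc(O[Si](C(C)C)(C(C)C)C(C)C)c1C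
F5 | step 11 | 5-[(3S)-3-hydroxy-6-methylhepta-1,5-dien-2-yl]-3-methoxy-2-methylphenol | COc1cc(C(=C)[C@@H](O)CC=C(C)C)cc(O)c1C
F6 | step 11 | (3S)-2-{3-methoxy-4-methyl-5-[(2E)-2-methylbut-2-enoyloxy]phenyl}-6-methylhepta-1,5-dien-3-yl (2E)-2-methylbut-2-enoate | COc1cc(C(=C)[C@@H](OC(=O)/C(C)=C/C)CC=C(C)C)cc(OC(=O)/C(C)=C/C)c1C
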